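**Plan**

- Enabling feature: in every furan the two α-carbons (C2, C5) are the termini and the two β-carbons (C3, C4) the inner carbons of a 1,3-diene. Ring C maps onto CH2=CH–C(=CH2)–R, rings A and B onto CH2=C(R)–CH=CH–CH2R'. The saturated C3 and C5 tethers keep the three dienes electronically separate.
- Retrosynthesis: the acrylate C=C of the side chain is cut first (Wittig), giving the ring A furfuryl silyl ether 22. All six C–O bonds of rings A, B and C are then cut together, which opens 22 to the acyclic hexaene 19.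
- 19 is cut at the inner C(sp2)–C(sp2) bond of the ring B diene and of the ring A diene (Suzuki–Miyaura). The pieces are bromotriene 4 (from hepta-1,6-diyne), a C9 linker from (S)-citronellol, and alkenylboronate 6.
- Forward order: the ring A diene is joined first (15 + 6), the other chain end is turned into an (E)-alkenylboronate, and coupling with 4 completes 19. The three rings then close together at oxygen in step 14, and the side chain is added last.
- Stereochemistry: the only stereocentre (S) is bought with (S)-citronellol and is never α to a carbonyl. Diene geometry comes from syn-hydroboration, boron–Wittig olefination and stereoretentive coupling; the E-acrylate comes from a stabilised ylide.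

Key step: step 14

Remark on the chemistry: the in-flask intermediates 20 and 21 form as stereoisomer mixtures at their new ring sp3 carbons (21 also as regioisomers); 21 is drawn as the isomer from proton loss at the ring CH2 next to the alkyl-bearing olefinic carbon, and all isomers should converge on 22.

**Route**

Step 1
Reactants: 1 hepta-1,6-diyne
Product: 3 2,6-dibromohepta-1,6-diene, via bis(alkenylborane) 2 (not isolated)
Conditions: B-Br-9-BBN (2.4 equiv), CH2Cl2, 0 °C → rt; then AcOH, 0 °C → rt
Reagents that add atoms: B-bromo-9-borabicyclo[3.3.1]nonane, BrB1C2CCCC1CCC2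
Why: Twofold syn-bromoboration of the terminal alkynes places bromine on the internal and boron on the terminal carbon, and protonolysis of the C–B bonds by acetic acid should leave a 2-bromo-1-alkene at each end.

Step 2
Reactants: 3 2,6-dibromohepta-1,6-diene
Product: 4 2-bromo-6-methylideneocta-1,7-diene
Conditions: 3 (3 equiv), vinylboronic acid pinacol ester (1 equiv), Pd(PPh3)4 (3 mol %), 3 M aq K3PO4, THF, 60 °C; excess 3 recovered
Reagents that add atoms: vinylboronic acid pinacol ester, C=CB1OC(C)(C)C(C)(C)O1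
Why: Suzuki–Miyaura coupling of an alkenyl bromide with a vinylboronate, held at the mono-coupling stage by the threefold excess of the cheap symmetric dibromide, should give the 2-substituted butadiene of ring C next to one untouched bromoalkene.

Step 3
Reactants: 5 tert-butyldimethyl(prop-2-yn-1-yloxy)silane
Product: 6 tert-butyldimethyl{[(2E)-3-(4,4,5,5-tetramethyl-1,3,2-dioxaborolan-2-yl)prop-2-en-1-yl]oxy}silane
Conditions: pinacolborane, Cp2Zr(H)Cl (10 mol %), Et3N (10 mol %), neat, 60 °C
Reagents that add atoms: pinacolborane, B1OC(C)(C)C(C)(C)O1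
Why: Zirconium-catalysed syn-hydroboration of a terminal alkyne with pinacolborane delivers boron to the terminal carbon and should give the (E)-alkenylboronate only.

Step 4
Reactants: 7 (S)-citronellol
Product: 8 tert-butyl{[(3S)-3,7-dimethyloct-6-en-1-yl]oxy}diphenylsilane
Conditions: TBDPSCl, imidazole, CH2Cl2, 0 °C → rt
Reagents that add atoms: tert-butyl(chloro)diphenylsilane, CC(C)(C)[Si](Cl)(c1ccccc1)c1ccccc1
Why: Standard silylation of a primary alcohol, with a silyl group chosen to withstand ozone, acetylide and the Lewis-acidic bromoborane of step 8.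

Step 5
Reactants: 8 tert-butyl{[(3S)-3,7-dimethyloct-6-en-1-yl]oxy}diphenylsilane
Product: 10 (4S)-6-[(tert-butyldiphenylsilyl)oxy]-4-methylhexan-1-ol, via secondary ozonide 9 (not isolated)
Conditions: O3, CH2Cl2, −78 °C, to faint blue; then NaBH4, MeOH, −78 °C → rt
Reagents that add atoms: ozone, [O-][O+]=O
Why: Ozonolysis cleaves the only C=C bond and reductive work-up with borohydride should take the ozonide directly to the primary alcohol, the remote stereocentre being untouched.

Step 6
Reactants: 10 (4S)-6-[(tert-butyldiphenylsilyl)oxy]-4-methylhexan-1-ol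
Product: 11 tert-butyl{[(3S)-6-iodo-3-methylhexyl]oxy}diphenylsilane
Conditions: I2, PPh3, imidazole, CH2Cl2, 0 °C → rt
Reagents that add atoms: iodine, II
Why: Appel-type iodination converts the primary alcohol to the iodide by SN2 displacement of the alkoxyphosphonium ion.

Step 7
Reactants: 11 tert-butyl{[(3S)-6-iodo-3-methylhexyl]oxy}diphenylsilane
Product: 12 tert-butyl{[(3S)-3-methyloct-7-yn-1-yl]oxy}diphenylsilane
Conditions: LiC≡CH·H2NCH2CH2NH2, DMSO, 10 °C → rt
Reagents that add atoms: lithium acetylide–ethylenediamine complex, [Li+].[C-]#C.NCCN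
Why: SN2 alkylation of lithium acetylide by an unhindered primary iodide in DMSO is a standard terminal-alkyne synthesis that silyl ethers tolerate.

Step 8
Reactants: 12 tert-butyl{[(3S)-3-methyloct-7-yn-1-yl]oxy}diphenylsilane
Product: 14 {[(3S)-7-bromo-3-methyloct-7-en-1-yl]oxy}(tert-butyl)diphenylsilane, via alkenylborane 13 (not isolated)
Conditions: B-Br-9-BBN (1.3 equiv), CH2Cl2, 0 °C; then AcOH, 0 °C → rt
Reagents that add atoms: B-bromo-9-borabicyclo[3.3.1]nonane, BrB1C2CCCC1CCC2
Why: Markovnikov syn-bromoboration of the terminal alkyne followed by protodeboronation, as in step 1, should give the 2-bromo-1-alkene.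

Step 9
Reactants: 14 {[(3S)-7-bromo-3-methyloct-7-en-1-yl]oxy}(tert-butyl)diphenylsilane
Product: 15 (3S)-7-bromo-3-methyloct-7-en-1-ol
Conditions: HF·pyridine, pyridine, THF, 0 °C → rt
Reagents that add atoms: none
Why: Buffered fluoride cleavage of the silyl ether spares the bromoalkene, and freeing this alcohol before the second silyl ether enters avoids any later need to tell two silyl ethers apart.

Step 10
Reactants: 15 (3S)-7-bromo-3-methyloct-7-en-1-ol; 6 tert-butyldimethyl{[(2E)-3-(4,4,5,5-tetramethyl-1,3,2-dioxaborolan-2-yl)prop-2-en-1-yl]oxy}silane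
Product: 16 (3S,8E)-10-[(tert-butyldimethylsilyl)oxy]-3-methyl-7-methylidenedec-8-en-1-ol
Conditions: Pd(PPh3)4 (5 mol %), 3 M aq K3PO4, THF, 55 °C
Reagents that add atoms: none
Why: Suzuki–Miyaura coupling of a 2-bromo-1-alkene with an (E)-alkenylboronate proceeds with retention at both partners, tolerates the free hydroxyl, and should build the E-configured diene of ring A.

Step 11
Reactants: 16 (3S,8E)-10-[(tert-butyldimethylsilyl)oxy]-3-methyl-7-methylidenedec-8-en-1-ol
Product: 17 (3S,8E)-10-[(tert-butyldimethylsilyl)oxy]-3-methyl-7-methylidenedec-8-enal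
Conditions: Dess–Martin periodinane, pyridine, CH2Cl2, 0 °C → rt
Reagents that add atoms: none
Why: Dess–Martin oxidation under buffered conditions should give the aldehyde without touching the diene or the allylic silyl ether, and the stereocentre, being β to the carbonyl, cannot epimerise.

Step 12
Reactants: 17 (3S,8E)-10-[(tert-butyldimethylsilyl)oxy]-3-methyl-7-methylidenedec-8-enal
Product: 18 tert-butyldimethyl{[(2E,8S,10E)-8-methyl-4-methylidene-11-(4,4,5,5-tetramethyl-1,3,2-dioxaborolan-2-yl)undeca-2,10-dien-1-yl]oxy}silane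
Conditions: CH2(Bpin)2, lithium 2,2,6,6-tetramethylpiperidide, THF, 0 °C; then 17, −78 °C → rt
Reagents that add atoms: bis(pinacolato)borylmethane, CC1(C)OB(CB2OC(C)(C)C(C)(C)O2)OC1(C)C
Why: Boron–Wittig olefination, in which the α-boryl carbanion adds to the aldehyde and syn-elimination of the B–O unit should give the trans-alkenylboronate.

Step 13
Reactants: 18 tert-butyldimethyl{[(2E,8S,10E)-8-methyl-4-methylidene-11-(4,4,5,5-tetramethyl-1,3,2-dioxaborolan-2-yl)undeca-2,10-dien-1-yl]oxy}silane; 4 2-bromo-6-methylideneocta-1,7-diene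
Product: 19 tert-butyldimethyl{[(2E,8S,10E)-8-methyl-4,12,16-trimethylideneoctadeca-2,10,17-trien-1-yl]oxy}silane
Conditions: PdCl2(dppf)·CH2Cl2 (5 mol %), 3 M aq K3PO4, THF, 50 °C, degassed, dark
Reagents that add atoms: none
Why: Suzuki–Miyaura coupling as in step 10 joins the two halves with retention of the E geometry and should create the ring B diene, completing the hexaene.

Step 14
Reactants: 19 tert-butyldimethyl{[(2E,8S,10E)-8-methyl-4,12,16-trimethylideneoctadeca-2,10,17-trien-1-yl]oxy}silane
Product: 22 tert-butyl({4-[(4S)-5-{4-[3-(furan-3-yl)propyl]furan-2-yl}-4-methylpentyl]furan-2-yl}methoxy)dimethylsilane, via tris(3,6-dihydro-1,2-dioxine) 20 (not isolated), via tris(2,5-dihydrofuran-2-ol) 21 (not isolated)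
Conditions: O2, tetraphenylporphyrin (1 mol %), CH2Cl2 (0.01 M), white LEDs, −20 °C; light off, argon purge; Et3N (0.3 equiv), 0 °C → rt; then camphorsulfonic acid (0.5 equiv), 4 Å MS, 0 °C → rt
Reagents that add atoms: dioxygen, O=O
Why: Proposed new method: each of the three insulated dienes should add singlet oxygen suprafacially in a [4+2] cycloaddition to a 3,6-dihydro-1,2-dioxine, triethylamine then removes a proton next to a peroxide oxygen (Kornblum–DeLaMare rearrangement) to give a cis γ-hydroxy enal or enone that closes to the hemiacetal, and acid dehydrates it to the furan. The closest known reaction type is this same photooxygenation, base and acid sequence on a single acyclic 1,3-diene; running it three times on one substrate in one flask is the untested part. Rings A, B and C each close at oxygen, first as the six-membered peroxide by cycloaddition across the diene termini and then as the five-membered ring by 5-exo-trig attack of the freed hydroxyl on the new carbonyl, so that both α-carbons of every furan are former diene termini. No stereocentre is created in the product, the transient sp3 centres of 20 and 21 are erased on aromatisation, and the methyl-bearing centre takes no part. The step needs cycloaddition to outrun the ene reaction at the allylic CH2 groups and needs the furans never to meet singlet oxygen. The substrate has no tri- or tetrasubstituted olefin, every diene is E-configured with an alkyl group on an inner carbon so the s-cis form is reachable, base and acid enter only after oxygen is purged, and both rearrangement regioisomers lead to the same furan.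

Step 15
Reactants: 22 tert-butyl({4-[(4S)-5-{4-[3-(furan-3-yl)propyl]furan-2-yl}-4-methylpentyl]furan-2-yl}methoxy)dimethylsilane
Product: 23 {4-[(4S)-5-{4-[3-(furan-3-yl)propyl]furan-2-yl}-4-methylpentyl]furan-2-yl}methanol
Conditions: TBAF, THF, 0 °C
Reagents that add atoms: none
Why: Fluoride cleavage of the primary silyl ether is reliable and furans are inert to it.

Step 16
Reactants: 23 {4-[(4S)-5-{4-[3-(furan-3-yl)propyl]furan-2-yl}-4-methylpentyl]furan-2-yl}methanol
Product: 25 ethyl (2E)-3-{4-[(4S)-5-{4-[3-(furan-3-yl)propyl]furan-2-yl}-4-methylpentyl]furan-2-yl}-2-methylprop-2-enoate, via furan-2-carbaldehyde 24 (not isolated)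
Conditions: MnO2, Ph3P=C(CH3)CO2Et, CH2Cl2, reflux
Reagents that add atoms: ethyl 2-(triphenyl-λ5-phosphanylidene)propanoate, CCOC(=O)C(C)=P(c1ccccc1)(c1ccccc1)c1ccccc1
Why: In this tandem oxidation–Wittig olefination MnO2 oxidises the activated furfuryl alcohol and the stabilised α-methyl ylide traps the aldehyde as it forms, which should give the E-trisubstituted enoate.

Step 17
Reactants: 25 ethyl (2E)-3-{4-[(4S)-5-{4-[3-(furan-3-yl)propyl]furan-2-yl}-4-methylpentyl]furan-2-yl}-2-methylprop-2-enoate
Product: 26 (2E)-3-{4-[(4S)-5-{4-[3-(furan-3-yl)propyl]furan-2-yl}-4-methylpentyl]furan-2-yl}-2-methylprop-2-enoic acid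
Conditions: LiOH, THF/MeOH/H2O, rt → 40 °C; then 1 M HCl to pH 3, 0 °C
Reagents that add atoms: lithium hydroxide, [Li+].[OH-]
Why: Saponification of the ethyl ester by hydroxide followed by brief cold acidification should release the acid without harming the furans or the olefin geometry.

**Compound list**

1 | hepta-1,6-diyne | C#CCCCC#C | starting material
2 | (1Z,6Z)-2,6-dibromo-1,7-bis(9-borabicyclo[3.3.1]nonan-9-yl)hepta-1,6-diene, formed in the flask | Br/C(CCC/C(Br)=C/B1C2CCCC1CCC2)=C\B1C2CCCC1CCC2 | intermediate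
3 | 2,6-dibromohepta-1,6-diene | C=C(Br)CCCC(Br)=C | intermediate
4 | 2-bromo-6-methylideneocta-1,7-diene | C=CC(=C)CCCC(Br)=C | intermediate
5 | tert-butyldimethyl(prop-2-yn-1-yloxy)silane | C#CCO[Si](C)(C)C(C)(C)C | starting material
6 | tert-butyldimethyl{[(2E)-3-(4,4,5,5-tetramethyl-1,3,2-dioxaborolan-2-yl)prop-2-en-1-yl]oxy}silane | CC(C)(C)[Si](C)(C)OC/C=C/B1OC(C)(C)C(C)(C)O1 | intermediate
7 | (S)-citronellol, (3S)-3,7-dimethyloct-6-en-1-ol | CC(C)=CCC[C@H](C)CCO | starting material
8 | tert-butyl{[(3S)-3,7-dimethyloct-6-en-1-yl]oxy}diphenylsilane | CC(C)=CCC[C@H](C)CCO[Si](c1ccccc1)(c1ccccc1)C(C)(C)C | intermediate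
9 | 3-{(3S)-5-[(tert-butyldiphenylsilyl)oxy]-3-methylpentyl}-5,5-dimethyl-1,2,4-trioxolane (secondary ozonide, both ring epimers), formed in the flask | CC1(C)OOC(CC[C@H](C)CCO[Si](c2ccccc2)(c2ccccc2)C(C)(C)C)O1 | intermediate
10 | (4S)-6-[(tert-butyldiphenylsilyl)oxy]-4-methylhexan-1-ol | OCCC[C@H](C)CCO[Si](c1ccccc1)(c1ccccc1)C(C)(C)C | intermediate
11 | tert-butyl{[(3S)-6-iodo-3-methylhexyl]oxy}diphenylsilane | ICCC[C@H](C)CCO[Si](c1ccccc1)(c1ccccc1)C(C)(C)C | intermediate
12 | tert-butyl{[(3S)-3-methyloct-7-yn-1-yl]oxy}diphenylsilane | C#CCCC[C@H](C)CCO[Si](c1ccccc1)(c1ccccc1)C(C)(C)C | intermediate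
13 | {[(3S,7Z)-8-(9-borabicyclo[3.3.1]nonan-9-yl)-7-bromo-3-methyloct-7-en-1-yl]oxy}(tert-butyl)diphenylsilane, formed in the flask | Br/C(CCC[C@H](C)CCO[Si](c1ccccc1)(c1ccccc1)C(C)(C)C)=C\B1C2CCCC1CCC2 | intermediate
14 | {[(3S)-7-bromo-3-methyloct-7-en-1-yl]oxy}(tert-butyl)diphenylsilane | C=C(Br)CCC[C@H](C)CCO[Si](c1ccccc1)(c1ccccc1)C(C)(C)C | intermediate
15 | (3S)-7-bromo-3-methyloct-7-en-1-ol | C=C(Br)CCC[C@H](C)CCO | intermediate
16 | (3S,8E)-10-[(tert-butyldimethylsilyl)oxy]-3-methyl-7-methylidenedec-8-en-1-ol | CC(C)(C)[Si](C)(C)OC/C=C/C(=C)CCC[C@H](C)CCO | intermediate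
17 | (3S,8E)-10-[(tert-butyldimethylsilyl)oxy]-3-methyl-7-methylidenedec-8-enal | CC(C)(C)[Si](C)(C)OC/C=C/C(=C)CCC[C@H](C)CC=O | intermediate
18 | tert-butyldimethyl{[(2E,8S,10E)-8-methyl-4-methylidene-11-(4,4,5,5-tetramethyl-1,3,2-dioxaborolan-2-yl)undeca-2,10-dien-1-yl]oxy}silane | CC(C)(C)[Si](C)(C)OC/C=C/C(=C)CCC[C@H](C)C/C=C/B1OC(C)(C)C(C)(C)O1 | intermediate
19 | tert-butyldimethyl{[(2E,8S,10E)-8-methyl-4,12,16-trimethylideneoctadeca-2,10,17-trien-1-yl]oxy}silane (hexaene with three isolated 1,3-dienes) | CC(C)(C)[Si](C)(C)OC/C=C/C(=C)CCC[C@H](C)C/C=C/C(=C)CCCC(=C)C=C | intermediate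
20 | tris(3,6-dihydro-1,2-dioxine): each diene of 19 bridged by O–O across its termini, methyl centre S, ring sp3 centres unassigned, formed in the flask | CC(C)(C)[Si](C)(C)OCC1OOCC(=C1)CCC[C@H](C)CC2OOCC(=C2)CCCC3=CCOOC3 | intermediate
21 | tris(2,5-dihydrofuran-2-ol): each dioxine of 20 rearranged to the cyclic hemiacetal, one regioisomer drawn, formed in the flask | CC(C)(C)[Si](C)(C)OCC1OC(O)C(=C1)CCC[C@H](C)CC2OC(O)C(=C2)CCCC3=CCOC3O | intermediate
22 | tert-butyl({4-[(4S)-5-{4-[3-(furan-3-yl)propyl]furan-2-yl}-4-methylpentyl]furan-2-yl}methoxy)dimethylsilane | CC(C)(C)[Si](C)(C)OCc1cc(CCC[C@H](C)Cc2cc(CCCc3ccoc3)co2)co1 | intermediate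
23 | {4-[(4S)-5-{4-[3-(furan-3-yl)propyl]furan-2-yl}-4-methylpentyl]furan-2-yl}methanol | OCc1cc(CCC[C@H](C)Cc2cc(CCCc3ccoc3)co2)co1 | intermediate
24 | 4-[(4S)-5-{4-[3-(furan-3-yl)propyl]furan-2-yl}-4-methylpentyl]furan-2-carbaldehyde, formed in the flask | O=Cc1cc(CCC[C@H](C)Cc2cc(CCCc3ccoc3)co2)co1 | intermediate
25 | ethyl (2E)-3-{4-[(4S)-5-{4-[3-(furan-3-yl)propyl]furan-2-yl}-4-methylpentyl]furan-2-yl}-2-methylprop-2-enoate | CCOC(=O)/C(C)=C/c1cc(CCC[C@H](C)Cc2cc(CCCc3ccoc3)co2)co1 | intermediate
26 | (2E)-3-{4-[(4S)-5-{4-[3-(furan-3-yl)propyl]furan-2-yl}-4-methylpentyl]furan-2-yl}-2-methylprop-2-enoic acid (CNP0088458.1) | C/C(=C\c1cc(CCC[C@H](C)Cc2cc(CCCc3ccoc3)co2)co1)C(=O)O | target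

**Step count and risks**

Total: 17 steps. Longest linear sequence: 14 steps (steps 4 to 17, from (S)-citronellol).

Steps most likely to fail:

1. Step 14, the only step carrying the new-method label. The ene reaction at the allylic CH2 groups may compete with cycloaddition, and the three dienes may be consumed at different rates, so that partly oxygenated material accumulates; the acid stage may also strip the furfuryl silyl ether. The fallback uses only known single-ring chemistry, sets out from 16 and 4 (each holding one diene) and comes back at 22. Compound 16 is taken alone through the same singlet-oxygen, Et3N and acid sequence, the known single-diene case, to give the ring A furan (3S)-6-[5-({[tert-butyl(dimethyl)silyl]oxy}methyl)furan-3-yl]-3-methylhexan-1-ol F1. Compound 4, whose bromoalkene is inert to singlet oxygen, is treated likewise to give the ring C furan 3-(4-bromopent-4-en-1-yl)furan F2. Dess–Martin oxidation of F1 gives the aldehyde (3S)-6-[5-({[tert-butyl(dimethyl)silyl]oxy}methyl)furan-3-yl]-3-methylhexanal F3. Ohira–Bestmann homologation (dimethyl (1-diazo-2-oxopropyl)phosphonate, K2CO3, MeOH) then gives the terminal alkyne tert-butyldimethyl({4-[(4S)-4-methylhept-6-yn-1-yl]furan-2-yl}methoxy)silane F4. Sonogashira coupling of F4 with F2 (Pd(PPh3)4, CuI, Et3N) gives the enyne tert-butyl({4-[(4S)-11-(furan-3-yl)-4-methyl-8-methylideneundec-6-yn-1-yl]furan-2-yl}methoxy)dimethylsilane F5. Dihydroxylation of its only non-aromatic olefin (OsO4 cat., N-methylmorpholine N-oxide, acetone/H2O) gives the alkynediol (6S)-9-[5-({[tert-butyl(dimethyl)silyl]oxy}methyl)furan-3-yl]-2-[3-(furan-3-yl)propyl]-6-methylnon-3-yne-1,2-diol F6. AgNO3-catalysed 5-endo-dig cyclisation of F6 with loss of water builds ring B and delivers 22. No furan is exposed to singlet oxygen in this sequence.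

2. Step 12. The lithiated bis(boronate) may enolise the aldehyde instead of adding to it, and the elimination may not be fully E-selective. The fallback reverses the polarity of the ring B coupling; it sets out from 17 and 4 and comes back at 19. Takai olefination of 17 (CHI3, CrCl2, THF) should give the (E)-alkenyl iodide tert-butyl{[(2E,8S,10E)-11-iodo-8-methyl-4-methylideneundeca-2,10-dien-1-yl]oxy}dimethylsilane F7. Miyaura borylation of 4 (B2pin2, PdCl2(PPh3)2, PPh3, KOPh, toluene, 50 °C) should give 4,4,5,5-tetramethyl-2-(6-methylideneocta-1,7-dien-2-yl)-1,3,2-dioxaborolane F8. Suzuki–Miyaura coupling of F7 with F8 (Pd(PPh3)4, aq K3PO4, THF) then gives 19.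

3. Step 8. The Lewis-acidic bromoborane may cleave the silyl ether, and hydrogen bromide released during protonolysis may add to the product. The fallback replaces the bromoalkene by an enol triflate; it sets out from 12 and comes back at 16. Gold-catalysed hydration of the alkyne (NaAuCl4 cat., MeOH/H2O) gives the methyl ketone (6S)-8-[(tert-butyldiphenylsilyl)oxy]-6-methyloctan-2-one F9. Kinetic enolisation toward the methyl group and O-triflation (KN(SiMe3)2, PhNTf2, THF, −78 °C) gives (6S)-8-[(tert-butyldiphenylsilyl)oxy]-6-methyloct-1-en-2-yl trifluoromethanesulfonate F10. HF·pyridine removes the silyl group to give (6S)-8-hydroxy-6-methyloct-1-en-2-yl trifluoromethanesulfonate F11. Suzuki–Miyaura coupling of F11 with 6 (Pd(PPh3)4, aq K3PO4, THF) then gives 16.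

**Further compounds**

F1 | step 14 | (3S)-6-[5-({[tert-butyl(dimethyl)silyl]oxy}methyl)furan-3-yl]-3-methylhexan-1-ol | CC(C)(C)[Si](C)(C)OCc1cc(CCC[C@H](C)CCO)co1
F2 | step 14 | 3-(4-bromopent-4-en-1-yl)furan | C=C(Br)CCCc1ccoc1
F3 | step 14 | (3S)-6-[5-({[tert-butyl(dimethyl)silyl]oxy}methyl)furan-3-yl]-3-methylhexanal | CC(C)(C)[Si](C)(C)OCc1cc(CCC[C@H](C)CC=O)co1
F4 | step 14 | tert-butyldimethyl({4-[(4S)-4-methylhept-6-yn-1-yl]furan-2-yl}methoxy)silane | CC(C)(C)[Si](C)(C)OCc1cc(CCC[C@H](C)CC#C)co1
F5 | step 14 | tert-butyl({4-[(4S)-11-(furan-3-yl)-4-methyl-8-methylideneundec-6-yn-1-yl]furan-2-yl}methoxy)dimethylsilane | CC(C)(C)[Si](C)(C)OCc1cc(CCC[C@H](C)CC#CC(=C)CCCc2ccoc2)co1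
F6 | step 14 | (6S)-9-[5-({[tert-butyl(dimethyl)silyl]oxy}methyl)furan-3-yl]-2-[3-(furan-3-yl)propyl]-6-methylnon-3-yne-1,2-diol (both C2 epimers) | CC(C)(C)[Si](C)(C)OCc1cc(CCC[C@H](C)CC#CC(O)(CO)CCCc2ccoc2)co1
F7 | step 12 | tert-butyl{[(2E,8S,10E)-11-iodo-8-methyl-4-methylideneundeca-2,10-dien-1-yl]oxy}dimethylsilane | CC(C)(C)[Si](C)(C)OC/C=C/C(=C)CCC[C@H](C)C/C=C/I
F8 | step 12 | 4,4,5,5-tetramethyl-2-(6-methylideneocta-1,7-dien-2-yl)-1,3,2-dioxaborolane | C=CC(=C)CCCC(=C)B1OC(C)(C)C(C)(C)O1
F9 | step 8 | (6S)-8-[(tert-butyldiphenylsilyl)oxy]-6-methyloctan-2-one | CC(=O)CCC[C@H](C)CCO[Si](c1ccccc1)(c1ccccc1)C(C)(C)C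
F10 | step 8 | (6S)-8-[(tert-butyldiphenylsilyl)oxy]-6-methyloct-1-en-2-yl trifluoromethanesulfonate | C=C(OS(=O)(=O)C(F)(F)F)CCC[C@H](C)CCO[Si](c1ccccc1)(c1ccccc1)C(C)(C)C
F11 | step 8 | (6S)-8-hydroxy-6-methyloct-1-en-2-yl trifluoromethanesulfonate | C=C(OS(=O)(=O)C(F)(F)F)CCC[C@H](C)CCO
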